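**Assumptions:** (+)-sclareolide (natural labdane series) and (E)-geranylacetone are purchased. The target's decalin is the sclareol-type (1R,2R,4aS,8aS) bicycle, and its ring-C stereocentre is (S).

## Retrosynthetic overview
1. Ambrein → Negishi sp3–sp2 disconnection at the C12–C13 bond. This gives a decalin primary iodide with the tertiary OH masked as its TES ether, and an (E)-trisubstituted alkenyl iodide.
2. The decalin iodide comes from (+)-sclareolide, which supplies all four decalin stereocentres and both decalin rings: LiAlH4, then TES protection, then Appel iodination.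
3. The alkenyl iodide comes from Zr-catalysed methylalumination/iodination of a terminal alkyne, which fixes the E-alkene.
4. The alkyne, which carries the only remaining stereocentre (ring C), is formed by a proposed new IDPi-catalysed, γ-selective (exo-methylene) asymmetric proton-initiated monocyclisation of an enyne. The enyne is made from geranylacetone.
5. Ring order: ring C is formed first (step 3); rings A/B are already present in sclareolide; the fragments are joined at the end.

## Route

**Step 1**
Reactants: 1 (E)-geranylacetone
Product: 2 (E)-6,10-dimethylundeca-1,5,9-trien-2-yl diethyl phosphate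
Conditions: LDA, THF, –78 °C; then ClP(O)(OEt)2, –78 °C → rt
Reagents that add atoms: diethyl chlorophosphate, ClP(=O)(OCC)OCC
Why: Kinetic deprotonation of the methyl ketone at CH3 followed by O-phosphorylation gives the terminal enol phosphate (Negishi-type ketone → enol phosphate); the minor internal regioisomer is removed by chromatography and no stereocentre is made.

**Step 2**
Reactants: 2
Product: 3 (E)-6,10-dimethylundeca-5,9-dien-1-yne
Conditions: LDA (3 equiv), THF, –78 °C → rt; aq. NH4Cl
Reagents that add atoms: none
Why: Excess LDA removes the vinylic proton and eliminates phosphate to give the terminal acetylide (enol phosphate → alkyne), and the E-trisubstituted and isopropylidene alkenes are inert to LDA.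

**Step 3**
Reactants: 3
Product: 4 (S)-1-(but-3-yn-1-yl)-2,2-dimethyl-6-methylenecyclohexane
Conditions: chiral IDPi Brønsted acid (3 mol %, enantiomer giving 5S), pentane/CH2Cl2 10:1, –20 °C, 72 h; Et3N quench
Reagents that add atoms: none (isomerisation)
Why: Proposed new method: the IDPi protonates the isopropylidene terminus (Markovnikov) concerted with a chair-like C4–C5 bond formation onto the E-trisubstituted alkene, and the confined chiral anion selects the alkene face, which sets C5 as (S); the resulting tight-ion-paired tertiary C10 cation is then deprotonated at the methyl group (exo-methylene) by the anion, the terminal alkyne being too poor a nucleophile to intercept it. The closest known reactions are IDPi-catalysed proton-initiated cyclisations of homofarnesol/nerolidol-type polyenes and terpene-cyclase monocyclisation to γ-type exo-methylene rings, and the new feature is the exo-selective, enantioselective E1 termination on a simple hydrocarbon.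

**Step 4**
Reactants: 4
Product: 5 (S)-1-[(E)-4-iodo-3-methylbut-3-en-1-yl]-2,2-dimethyl-6-methylenecyclohexane
Conditions: Me3Al, cat. Cp2ZrCl2, ClCH2CH2Cl, rt; then I2, THF, –30 → 0 °C
Reagents that add atoms: trimethylaluminium, C[Al](C)C (gives the C-methyl); iodine, II
Why: Negishi Zr-catalysed syn-methylalumination of a terminal alkyne places Me on the internal carbon and Al on the terminal carbon, and iodinolysis with retention gives the E-vinyl iodide, while the hindered 1,1-disubstituted alkene is unreactive.

**Step 5**
Reactants: 6 (+)-sclareolide
Product: 7 ambradiol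
Conditions: LiAlH4, THF, 0 °C → rt; Fieser work-up
Reagents that add atoms: none
Why: Hydride reduction of the lactone cleaves the acyl–O bond, so the C8–O bond and all four decalin stereocentres are untouched.

**Step 6**
Reactants: 7
Product: 8 bis-TES ether
Conditions: TESOTf (2.6 equiv), 2,6-lutidine, CH2Cl2, –78 → 0 °C
Reagents that add atoms: triethylsilyl triflate, CC[Si](CC)(CC)OS(=O)(=O)C(F)(F)F
Why: Silylation masks the tertiary OH, which would otherwise close onto the activated primary carbon to give Ambrox in step 8.

**Step 7**
Reactants: 8
Product: 9 primary alcohol with tertiary OTES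
Conditions: PPTS (cat.), MeOH, 0 °C → rt
Reagents that add atoms: none
Why: Mild acidic methanolysis removes the primary TES ether selectively, while the hindered tertiary TES ether survives.

**Step 8**
Reactants: 9
Product: 10 primary iodide
Conditions: PPh3, imidazole, I2, CH2Cl2, 0 °C → rt
Reagents that add atoms: iodine, II
Why: Appel iodination by SN2 at the primary carbinol carbon, with the tertiary silyl ether inert.

**Step 9**
Reactants: 10 (decalin iodide) and 5 (alkenyl iodide)
Product: 11 TES-protected ambrein
Conditions: (a) Zn dust, cat. I2, DMA, 50 °C; (b) 5, Pd(PPh3)4 (5 mol %), THF/DMA, 50 °C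
Reagents that add atoms: none
Why: Negishi coupling of the in-situ primary alkylzinc iodide with the alkenyl iodide forms the C12–C13 bond with retention of E geometry, and the TES ether, both alkenes and all stereocentres are untouched.

**Step 10**
Reactants: 11
Product: 12 ambrein
Conditions: TBAF, THF, 45 °C
Reagents that add atoms: none
Why: Fluoride cleaves the tertiary TES ether under basic, non-ionising conditions, so the C8 configuration is retained.

## Compound list
1 | (E)-geranylacetone, (E)-6,10-dimethylundeca-5,9-dien-2-one | CC(=O)CC/C=C(C)/CCC=C(C)C | starting material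
2 | (E)-6,10-dimethylundeca-1,5,9-trien-2-yl diethyl phosphate | C=C(CC/C=C(C)/CCC=C(C)C)OP(=O)(OCC)OCC | intermediate
3 | (E)-6,10-dimethylundeca-5,9-dien-1-yne | C#CCC/C=C(C)/CCC=C(C)C | intermediate
4 | (S)-1-(but-3-yn-1-yl)-2,2-dimethyl-6-methylenecyclohexane | C=C1CCCC(C)(C)[C@@H]1CCC#C | intermediate
5 | (S)-1-[(E)-4-iodo-3-methylbut-3-en-1-yl]-2,2-dimethyl-6-methylenecyclohexane | C=C1CCCC(C)(C)[C@@H]1CC/C(C)=C/I | intermediate
6 | (+)-sclareolide, (3aR,5aS,9aS,9bR) | O=C1C[C@@H]2[C@@]3(C)CCCC(C)(C)[C@@H]3CC[C@@]2(C)O1 | starting material
7 | ambradiol, (1R,2R,4aS,8aS)-1-(2-hydroxyethyl)-2,5,5,8a-tetramethyldecahydronaphthalen-2-ol | OCC[C@@H]1[C@@]2(C)CCCC(C)(C)[C@@H]2CC[C@@]1(C)O | intermediate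
8 | bis-triethylsilyl ether of 7 | CC[Si](CC)(CC)OCC[C@@H]1[C@@]2(C)CCCC(C)(C)[C@@H]2CC[C@@]1(C)O[Si](CC)(CC)CC | intermediate
9 | 2-[(1R,2R,4aS,8aS)-2,5,5,8a-tetramethyl-2-(triethylsilyloxy)decahydronaphthalen-1-yl]ethanol | OCC[C@@H]1[C@@]2(C)CCCC(C)(C)[C@@H]2CC[C@@]1(C)O[Si](CC)(CC)CC | intermediate
10 | (1R,2R,4aS,8aS)-1-(2-iodoethyl)-2,5,5,8a-tetramethyl-2-(triethylsilyloxy)decahydronaphthalene | ICC[C@@H]1[C@@]2(C)CCCC(C)(C)[C@@H]2CC[C@@]1(C)O[Si](CC)(CC)CC | intermediate
11 | TES ether of ambrein | C=C1CCCC(C)(C)[C@@H]1CC/C(C)=C/CC[C@@H]1[C@@]2(C)CCCC(C)(C)[C@@H]2CC[C@@]1(C)O[Si](CC)(CC)CC | intermediate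
12 | ambrein, (1R,2R,4aS,8aS)-1-{(3E)-6-[(1S)-2,2-dimethyl-6-methylidenecyclohexyl]-4-methylhex-3-en-1-yl}-2,5,5,8a-tetramethyldecahydronaphthalen-2-ol | C=C1CCCC(C)(C)[C@@H]1CC/C(C)=C/CC[C@@H]1[C@@]2(C)CCCC(C)(C)[C@@H]2CC[C@@]1(C)O | target

## Totals
- Total steps: 10.
- Longest linear sequence: 6 steps, either 1→2→3→4→9→10 or 5→6→7→8→9→10.

## Three steps most likely to fail
1. **Step 3 (proposed new IDPi exo-selective monocyclisation).** The exo/endo (γ/α) selectivity and the enantioselectivity are unproven, and the exo-methylene product can be re-protonated and isomerise to the endocyclic or tetrasubstituted alkene, which would racemise C5.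
   - Fallback (known chemistry, different mechanism): make ethyl (E)-5,9-dimethyldeca-4,8-dienoate from geranyl bromide and diethyl malonate (alkylation, then Krapcho). Apply Shi asymmetric epoxidation of the terminal olefin, then Cp2TiCl-catalysed radical epoxide cyclisation, which gives the 3-hydroxy exo-methylene ring with C5 set by the epoxide configuration. Remove the 3-OH by Barton–McCombie deoxygenation, then DIBAL to the aldehyde and Ohira–Bestmann to the alkyne 4.
2. **Step 9 (Negishi coupling of a hindered trisubstituted alkenyl iodide with the alkylzinc).** It may suffer from slow coupling, homocoupling or β-hydride-derived reduction.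
   - Fallback: form the alkenyl Grignard from 5 (iPrMgCl·LiCl) and couple it with iodide 10 under Fe(acac)3/NMP or Li2CuCl4 catalysis (Kumada-type); alternatively use Ni-catalysed reductive cross-electrophile coupling of 5 and 10.
3. **Step 2 (regioselectivity of enol phosphate formation and elimination).** Kinetic enolisation at CH2 rather than CH3 would give internal alkyne or allene by-products.
   - Fallback: build alkyne 3 from geranyl bromide by malonate alkylation and Krapcho decarboxylation, then DIBAL reduction to the aldehyde and Ohira–Bestmann homologation, which avoids ketone enolisation altogether.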